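**Assumptions.** The SMILES is taken as drawn (4′-OMe, 3′-OH). Locants: C2/C3 are the dihydrobenzofuran carbons. C1′–C6′ is the cyclohexane, with C1′ the carbinol, C3′ bearing OH and C4′ bearing OMe. Target configuration is (2S,3R,1′S,3′S,4′S): 2,3-trans, 1′-OH/3′-OH cis, 3′-OH/4′-OMe trans.

## Retrosynthetic overview
1. C3′-OH/C4′-OMe come from trans-diaxial methanolysis of a cis-hydroxy-epoxide. That epoxide comes from C1′-OH-directed epoxidation of a 1-substituted cyclohex-3-en-1-ol.
2. O1–C2 closes the dihydrobenzofuran ring, which is formed last. A phenoxide opens a C1′/C2 spiro-epoxide in 5-exo mode; the epoxide is made from the erythro C2,C1′-diol, so C2 is inverted twice (net retention).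
3. C1′-OH comes from hydride opening of a C1′–C6′ epoxide. That epoxide is installed by C2-OH-directed vanadium epoxidation of a cyclohexa-1,4-dienyl carbinol (C2→C1′ relay).
4. C2–C3 comes from an Evans syn-aldol between an o-silyloxyarylacetyl oxazolidinone and cyclohexa-1,4-diene-1-carbaldehyde.
5. Ring order: the carbocycle is made first (Diels–Alder), the arene is bought (methyl dihydroferulate), and the O-heterocycle is made second.

## Route

**Step 1**
Reactants: 1 methyl 3-(4-hydroxy-3-methoxyphenyl)propanoate
Product: 2 methyl 3-(3-bromo-4-hydroxy-5-methoxyphenyl)propanoate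
Conditions: Br2 (1.0 equiv), t-BuNH2 (2 equiv), toluene/CH2Cl2, −78 °C → rt
Reagents that add atoms: bromine, BrBr
Why: In this amine-mediated ortho-bromination (SEAr), the N-bromoamine hydrogen-bonded to the phenol delivers Br to the only free position ortho to OH rather than para to OMe; no stereocentre is formed.

**Step 2**
Reactants: 2
Product: 3 methyl 3-[3-bromo-4-(tert-butyldimethylsilyloxy)-5-methoxyphenyl]propanoate
Conditions: TBSCl, imidazole, DMF, rt
Reagents that add atoms: TBSCl, CC(C)(C)[Si](C)(C)Cl
Why: This phenol silylation gives an aryl TBS ether that survives Zn/Pd, the boron aldol, V/TBHP, LiAlH4 and NaH, and later serves as the fluoride trigger for ring closure.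

**Step 3**
Reactants: 4 (S)-4-benzyl-1,3-oxazolidin-2-one; 5 bromoacetyl bromide
Product: 6 (S)-4-benzyl-3-(2-bromoacetyl)oxazolidin-2-one
Conditions: n-BuLi, THF, −78 °C; then 5, −78 → 0 °C
Reagents that add atoms: none
Why: This is N-acylation of the lithiated Evans auxiliary, and the auxiliary stereocentre is untouched.

**Step 4**
Reactants: 3; 6
Product: 7 (S)-4-benzyl-3-{2-[2-(TBSO)-3-methoxy-5-(3-methoxy-3-oxopropyl)phenyl]acetyl}oxazolidin-2-one
Conditions: 6 (1.5 equiv), activated Zn, THF, rt; then 3, Pd(dba)2 (3 mol %), Q-Phos (3 mol %), THF, 50 °C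
Reagents that add atoms: none
Why: A Reformatsky zinc enolate undergoes Pd-catalysed α-arylation (Negishi-type) under near-neutral conditions that tolerate the ester, silyl ether and imide; no new stereocentre is formed.

**Step 5**
Reactants: 8 buta-1,3-diene; 9 methyl propiolate
Product: 10 methyl cyclohexa-1,4-diene-1-carboxylate
Conditions: 8 (excess), BHT, toluene, sealed tube, 120 °C
Reagents that add atoms: none
Why: A thermal Diels–Alder [4+2] reaction with an alkyne dienophile gives the skipped diene directly, which forms the carbocycle.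

**Step 6**
Reactants: 10
Product: 11 (cyclohexa-1,4-dien-1-yl)methanol
Conditions: DIBAL-H (2.2 equiv), CH2Cl2, −78 °C
Reagents that add atoms: none
Why: This is a 1,2-reduction of the enoate, and both alkenes are untouched.

**Step 7**
Reactants: 11
Product: 12 cyclohexa-1,4-diene-1-carbaldehyde (used at once)
Conditions: Dess–Martin periodinane, NaHCO3, CH2Cl2, 0 °C
Reagents that add atoms: none
Why: The buffered Dess–Martin oxidation is non-basic and does not dehydrogenate, so the 1,4-diene is not aromatised.

**Step 8**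
Reactants: 7; 12
Product: 13 (4S)-4-benzyl-3-[(2S,3S)-2-aryl-3-(cyclohexa-1,4-dien-1-yl)-3-hydroxypropanoyl]oxazolidin-2-one, where aryl = 2-TBSO-3-MeO-5-(3-methoxy-3-oxopropyl)phenyl
Conditions: n-Bu2BOTf, Et3N, CH2Cl2, −78 → 0 °C; 12, −78 → 0 °C; pH 7 buffer, H2O2/MeOH
Reagents that add atoms: none
Why: In this Evans boron syn-aldol, the Z-enolate reacts through a Zimmerman–Traxler chair on the face opposite the benzyl group, which sets C3 and C2 (the future 3R,2S).

**Step 9**
Reactants: 13
Product: 14 the same imide carrying (3S)-3-hydroxy-3-[(1S,6S)-7-oxabicyclo[4.1.0]hept-3-en-1-yl]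
Conditions: VO(acac)2 (5 mol %), t-BuOOH (1.2 equiv, decane), CH2Cl2, 0 °C
Reagents that add atoms: tert-butyl hydroperoxide, CC(C)(C)OO
Why: In this hydroxyl-directed vanadium epoxidation only the allylic trisubstituted alkene reacts, and the A(1,2)-minimised transition state (C2–H eclipsing ring C2′H2) gives the erythro epoxy alcohol, setting C1′ (S).

**Step 10**
Reactants: 14
Product: 15 (1S)-1-{(1S,2R)-2-[2-TBSO-5-(3-hydroxypropyl)-3-methoxyphenyl]-1,3-dihydroxypropyl}cyclohex-3-en-1-ol (auxiliary 4 recovered)
Conditions: LiAlH4 (5 equiv), THF, 0 °C → rt; Rochelle salt work-up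
Reagents that add atoms: none
Why: In this global hydride reduction, SN2 attack at the less substituted C6′ leaves the C1′–O bond and configuration intact, while the imide and ester become the two primary alcohols and C2/C3 are untouched.

**Step 11**
Reactants: 15
Product: 16 bis(primary O-TBS) ether of 15, with C2-OH and C1′-OH free
Conditions: TBSCl (2.2 equiv), imidazole, CH2Cl2, 0 °C
Reagents that add atoms: TBSCl, CC(C)(C)[Si](C)(C)Cl
Why: Sterically selective silylation masks the two primary alcohols; in particular C3-CH2OH could otherwise be activated and close an isomeric five-membered ring.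

**Step 12**
Reactants: 16
Product: 17 (2R,3S)-2-{(1R)-1-[2-TBSO-3-methoxy-5-(3-TBSO-propyl)phenyl]-2-(TBSO)ethyl}-1-oxaspiro[2.5]oct-5-ene
Conditions: MsCl, Et3N, CH2Cl2, −20 °C; then NaH, THF, 0 °C
Reagents that add atoms: none (the mesylate is lost)
Why: Mesylation of the only acylable OH is followed by 3-exo-tet Williamson closure by the C1′ alkoxide, which is the first inversion at C2 and is done while the phenol is still masked so that direct phenoxide SN2 cannot compete.

**Step 13**
Reactants: 17
Product: 18 (1S)-1-[(2S,3R)-3-(hydroxymethyl)-5-(3-hydroxypropyl)-7-methoxy-2,3-dihydrobenzofuran-2-yl]cyclohex-3-en-1-ol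
Conditions: TBAF (4 equiv), THF, rt → 50 °C
Reagents that add atoms: none
Why: Desilylation frees the phenoxide, which opens the epoxide in 5-exo-tet mode at the less substituted C2; this second inversion gives net retention (2S), places C2 trans to C3-CH2OH, and releases C1′-OH.

**Step 14**
Reactants: 18
Product: 19 (1S,3S,6R)-3-[(2S,3R)-3-(hydroxymethyl)-5-(3-hydroxypropyl)-7-methoxy-2,3-dihydrobenzofuran-2-yl]-7-oxabicyclo[4.1.0]heptan-3-ol
Conditions: VO(acac)2 (5 mol %), t-BuOOH, CH2Cl2, 0 °C → rt
Reagents that add atoms: tert-butyl hydroperoxide, CC(C)(C)OO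
Why: In this homoallylic OH-directed epoxidation, the axial C1′-OH (the bulky C2 substituent being equatorial) delivers oxygen to its own face, giving the cis epoxide.

**Step 15**
Reactants: 19
Product: 20 target
Conditions: CSA (10 mol %), MeOH, 0 °C → rt
Reagents that add atoms: methanol, CO
Why: Acid-catalysed epoxide methanolysis follows Fürst–Plattner control, so MeOH attacks C4′ anti-diaxially (R→S) while C3′–O is retained (S); attack at C3′ would be syn-axial to the C1′ substituent and closer to the electron-withdrawing C1′–O.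

## Compound list
1 | methyl 3-(4-hydroxy-3-methoxyphenyl)propanoate | COC(=O)CCc1ccc(O)c(OC)c1 | starting material
2 | methyl 3-(3-bromo-4-hydroxy-5-methoxyphenyl)propanoate | COC(=O)CCc1cc(Br)c(O)c(OC)c1 | intermediate
3 | aryl TBS ether of 2 | COC(=O)CCc1cc(Br)c(O[Si](C)(C)C(C)(C)C)c(OC)c1 | intermediate
4 | (S)-4-benzyloxazolidin-2-one | O=C1N[C@@H](Cc2ccccc2)CO1 | starting material
5 | bromoacetyl bromide | O=C(Br)CBr | starting material
6 | (S)-4-benzyl-3-(2-bromoacetyl)oxazolidin-2-one | O=C(CBr)N1[C@@H](Cc2ccccc2)COC1=O | intermediate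
7 | arylacetyl imide | COC(=O)CCc1cc(CC(=O)N2[C@@H](Cc3ccccc3)COC2=O)c(O[Si](C)(C)C(C)(C)C)c(OC)c1 | intermediate
8 | buta-1,3-diene | C=CC=C | starting material
9 | methyl propiolate | C#CC(=O)OC | starting material
10 | methyl cyclohexa-1,4-diene-1-carboxylate | COC(=O)C1=CCC=CC1 | intermediate
11 | (cyclohexa-1,4-dien-1-yl)methanol | OCC1=CCC=CC1 | intermediate
12 | cyclohexa-1,4-diene-1-carbaldehyde | O=CC1=CCC=CC1 | intermediate
13 | (2S,3S) syn-aldol imide | O=C(N1[C@@H](Cc2ccccc2)COC1=O)[C@@H](c1cc(CCC(=O)OC)cc(OC)c1O[Si](C)(C)C(C)(C)C)[C@H](O)C1=CCC=CC1 | intermediate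
14 | erythro epoxy alcohol imide, (1S,6S)-epoxide | O=C(N1[C@@H](Cc2ccccc2)COC1=O)[C@@H](c1cc(CCC(=O)OC)cc(OC)c1O[Si](C)(C)C(C)(C)C)[C@H](O)[C@@]12CC=CC[C@@H]1O2 | intermediate
15 | tetraol (aryl OTBS) | OC[C@@H](c1cc(CCCO)cc(OC)c1O[Si](C)(C)C(C)(C)C)[C@H](O)[C@]1(O)CCC=CC1 | intermediate
16 | tris-TBS diol | CC(C)(C)[Si](C)(C)OC[C@@H](c1cc(CCCO[Si](C)(C)C(C)(C)C)cc(OC)c1O[Si](C)(C)C(C)(C)C)[C@H](O)[C@]1(O)CCC=CC1 | intermediate
17 | (2R,3S)-spiro-epoxide | CC(C)(C)[Si](C)(C)OC[C@@H](c1cc(CCCO[Si](C)(C)C(C)(C)C)cc(OC)c1O[Si](C)(C)C(C)(C)C)[C@H]1O[C@]12CCC=CC2 | intermediate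
18 | trans-dihydrobenzofuranyl cyclohex-3-en-1-ol | COc1cc(CCCO)cc2c1O[C@H]([C@]1(O)CCC=CC1)[C@H]2CO | intermediate
19 | cis-hydroxy epoxide | COc1cc(CCCO)cc2c1O[C@H]([C@]1(O)CC[C@H]3O[C@H]3C1)[C@H]2CO | intermediate
20 | (1S,3S,4S)-1-[(2S,3R)-3-(hydroxymethyl)-5-(3-hydroxypropyl)-7-methoxy-2,3-dihydrobenzofuran-2-yl]-4-methoxycyclohexane-1,3-diol | COc1cc(CCCO)cc2c1O[C@H]([C@]1(O)CC[C@H](OC)[C@@H](O)C1)[C@H]2CO | target

## Count
Total steps: 15.
Longest linear sequence: 11 (steps 1, 2, 4, 8–15; the branch 5–7, 8–15 is equally long).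

## Three steps most likely to fail, with fallbacks
1. **Step 4.** Arylation of an imide zinc enolate with an ortho-silyloxy aryl bromide may suffer self-condensation or protodezincation.
   Fallback: drop the cross-coupling. O-allylate 1, run the aromatic Claisen rearrangement, protect as TBS, cleave the allyl group (OsO4/NaIO4 then Pinnick) to the arylacetic acid, and acylate 4 through the mixed anhydride. This adds 3 steps.
2. **Step 9.** V/TBHP on the aldol diene may cause aromatisation, over-epoxidation, imide participation or eroded dr.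
   Fallback: install C1′–O before the coupling under reagent control. Carry out Sharpless asymmetric epoxidation of 11 with L-(+)-DET, oxidise to the epoxy-aldehyde, and use it as the acceptor in the Evans aldol, which gives 14 directly.
3. **Steps 12/13.** The double-inversion relay may be undermined by silyl migration, semipinacol shift or sluggish closure at the hindered C2.
   Fallback: form the other C–O bond instead. Carry the phenol as its aryl triflate and close O1–C7a by Pd-catalysed intramolecular C–O coupling of the free C2-OH. The aldol oxygen then becomes O1 and the C2–O bond is never broken, so C2 is retained.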